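Flemistrictin D has a single alkene, C3=C4 of the pyran ring. C4 is attached to arene carbon C4a, and C3 sits beside quaternary C2, whose oxygen O1 is bound to C8a. Cutting C3=C4 therefore gives a hexasubstituted benzene with a vinyl group at C4a and a 1,1-dimethylallyl ether at C8a. The C5 and C8 phenols are masked as MOM ethers, and the C6 dihydrocinnamoyl and C7 methoxy groups are already in place. Ring-closing metathesis makes this bond, closes the 2H-pyran and expels ethene in one operation. The O1 phenol is kept apart from the other two by a benzyl ether that is removed during chalcone hydrogenation.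

Key step: step 10

Remark: the target has no stereocentre (C2 carries two identical methyl groups) and its only alkene is held cis by the ring, so it is achiral and no enantiocontrol is needed.

Step 1
Reactants: 1 1-(2,4-dihydroxy-6-methoxyphenyl)ethan-1-one
Product: 2 1-[4-(benzyloxy)-2-hydroxy-6-methoxyphenyl]ethan-1-one
Conditions: BnBr (1.05 equiv), K2CO3, acetone, reflux
Reagents that add atoms: benzyl bromide, BrCc1ccccc1
Why: Williamson etherification that is chemoselective because the C2 hydroxyl is locked in a hydrogen bond to the acetyl carbonyl, so only the free, more acidic C4 phenol (the later O1 of the chromene) is alkylated.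

Step 2
Reactants: 2 1-[4-(benzyloxy)-2-hydroxy-6-methoxyphenyl]ethan-1-one
Product: 4 1-[4-(benzyloxy)-3,6-dihydroxy-2-methoxyphenyl]ethan-1-one, via aryl potassium sulfate 3 (not isolated)
Conditions: K2S2O8, 10% aq NaOH, pyridine, 15 °C to rt; acidify to pH 4, extract unreacted 2; then conc. HCl, N2, 85 °C
Reagents that add atoms: potassium peroxodisulfate, [K+].[K+].[O-]S(=O)(=O)OOS(=O)(=O)[O-]
Why: Elbs persulfate oxidation, in which the phenoxide of the chelated hydroxyl attacks the peroxide oxygen through its unsubstituted para carbon (the later C8, further activated by two ortho alkoxy groups), and brief acid hydrolysis of the water-soluble sulfate monoester then frees the hydroquinone without touching the benzyl ether, the methyl ether or the ketone.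

Step 3
Reactants: 4 1-[4-(benzyloxy)-3,6-dihydroxy-2-methoxyphenyl]ethan-1-one
Product: 6 1-[4-(benzyloxy)-2-methoxy-3,6-bis(methoxymethoxy)phenyl]ethan-1-one, via disodium bis-phenoxide 5 (not isolated)
Conditions: NaH (2.3 equiv), DMF, 0 °C, Ar; then MOMCl (2.5 equiv), 0 °C to rt
Reagents that add atoms: chloromethyl methyl ether, COCCl
Why: Double Williamson-type O-alkylation with an α-chloro ether (MOM acetal formation), in which full deprotonation with sodium hydride overcomes the chelation of the hydroxyl beside the acetyl group and the two phenols are the only sites deprotonated at this base loading.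

Step 4
Reactants: 6 1-[4-(benzyloxy)-2-methoxy-3,6-bis(methoxymethoxy)phenyl]ethan-1-one; 7 benzaldehyde
Product: 8 (E)-1-[4-(benzyloxy)-2-methoxy-3,6-bis(methoxymethoxy)phenyl]-3-phenylprop-2-en-1-one
Conditions: KOH, EtOH–H2O, rt
Reagents that add atoms: none
Why: Claisen–Schmidt condensation, in which only the methyl ketone can enolise and only benzaldehyde can accept, E1cB loss of water gives the conjugated E enone, and all ether and acetal groups are inert to hydroxide.

Step 5
Reactants: 8 (E)-1-[4-(benzyloxy)-2-methoxy-3,6-bis(methoxymethoxy)phenyl]-3-phenylprop-2-en-1-one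
Product: 9 1-[4-hydroxy-2-methoxy-3,6-bis(methoxymethoxy)phenyl]-3-phenylpropan-1-one
Conditions: H2 (1 atm), 10% Pd/C, EtOAc–EtOH, rt
Reagents that add atoms: none
Why: Heterogeneous catalytic hydrogenation saturates the enone C=C and hydrogenolyses the aryl benzyl ether in the same flask, which unmasks only the phenol destined to become O1, while the twisted di-ortho-substituted aryl ketone and the MOM acetals resist 1 atm of hydrogen in neutral solvent.

Step 6
Reactants: 9 1-[4-hydroxy-2-methoxy-3,6-bis(methoxymethoxy)phenyl]-3-phenylpropan-1-one
Product: 10 1-[4-hydroxy-5-iodo-2-methoxy-3,6-bis(methoxymethoxy)phenyl]-3-phenylpropan-1-one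
Conditions: NIS (1.05 equiv), MeCN, 0 °C, dark
Reagents that add atoms: N-iodosuccinimide, O=C1CCC(=O)N1I
Why: Electrophilic aromatic iodination at the one remaining ring CH (the later C4a), which lies ortho to the free phenol and to an OMOM group and para to the methoxy group, so a neutral iodonium source suffices and the acid-labile acetals are not endangered.

Step 7
Reactants: 10 1-[4-hydroxy-5-iodo-2-methoxy-3,6-bis(methoxymethoxy)phenyl]-3-phenylpropan-1-one; 11 4,4,5,5-tetramethyl-2-vinyl-1,3,2-dioxaborolane
Product: 12 1-[4-hydroxy-2-methoxy-3,6-bis(methoxymethoxy)-5-vinylphenyl]-3-phenylpropan-1-one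
Conditions: Pd(dppf)Cl2·CH2Cl2 (5 mol %), K2CO3, 1,4-dioxane–H2O (4:1), 80 °C
Reagents that add atoms: none
Why: Suzuki–Miyaura cross-coupling of an aryl iodide with a vinylboronate, in which oxidative addition into the C–I bond remains easy despite the two ortho substituents and the phenol, ketone and acetals tolerate aqueous carbonate.

Step 8
Reactants: 13 2-methylbut-3-en-2-ol
Product: 15 tert-butyl 2-methylbut-3-en-2-yl carbonate, via lithium alkoxide 14 (not isolated)
Conditions: n-BuLi, THF, −78 to 0 °C; then Boc2O, 0 °C to rt; aqueous work-up
Reagents that add atoms: di-tert-butyl dicarbonate, CC(C)(C)OC(=O)OC(=O)OC(C)(C)C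
Why: Acylation of a pre-formed tertiary alkoxide by Boc anhydride (mixed carbonate formation), with deprotonation making up for the low nucleophilicity of the tertiary alcohol.

Step 9
Reactants: 12 1-[4-hydroxy-2-methoxy-3,6-bis(methoxymethoxy)-5-vinylphenyl]-3-phenylpropan-1-one; 15 tert-butyl 2-methylbut-3-en-2-yl carbonate
Product: 16 1-[2-methoxy-3,6-bis(methoxymethoxy)-4-(2-methylbut-3-en-2-yloxy)-5-vinylphenyl]-3-phenylpropan-1-one
Conditions: Pd(PPh3)4 (5 mol %), 15 (1.3 equiv), degassed THF, 0 °C
Reagents that add atoms: none
Why: Decarboxylative Tsuji–Trost O-allylation, in which palladium(0) ionises the carbonate to the 1,1-dimethyl-π-allyl cation and tert-butoxide, the latter deprotonates the only free phenol, and at low temperature the phenoxide adds under kinetic control to the more substituted, more positively charged allyl terminus to give the tertiary ether.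

Step 10
Reactants: 16 1-[2-methoxy-3,6-bis(methoxymethoxy)-4-(2-methylbut-3-en-2-yloxy)-5-vinylphenyl]-3-phenylpropan-1-one
Product: 17 1-[7-methoxy-5,8-bis(methoxymethoxy)-2,2-dimethyl-2H-chromen-6-yl]-3-phenylpropan-1-one
Conditions: Grubbs II (5 mol %), 1,4-benzoquinone (10 mol %), degassed CH2Cl2 (5 mM), 40 °C
Reagents that add atoms: none
Why: Olefin metathesis by the [2+2]/retro-[2+2] cycle: the ruthenium carbene should first take up the aryl vinyl group, the resulting aryl-bound benzylidene adds across the monosubstituted alkene of the nearby ether chain, and collapse of the ruthenacyclobutane creates C3=C4 while Ru=CH2 carries the chain and ethene escapes. The closest known reaction type is ring-closing metathesis of o-vinylaryl allyl ethers to 2H-chromenes, which with NHC-bearing ruthenium catalysts also accepts a fully substituted allylic carbon. The single new ring, the six-membered 2H-pyran (O1–C2–C3=C4–C4a–C8a), closes by intramolecular diene metathesis between two terminal alkenes fixed ortho to each other, and the two methyl groups on C2 bias the chain towards the folded conformer (Thorpe–Ingold effect). No stereocentre is created and the ring size permits only the Z alkene. The step needs cyclisation ahead of intermolecular metathesis and an intact tertiary allyl aryl ether: dilution and the ortho tether secure the first, while C4a, C8 and C6 (both ortho positions and the para position of the C8a oxygen) are all substituted, so an aromatic Claisen shift finds no carbon at which it could rearomatise, and the neutral medium at 40 °C offers no path to ionisation. Benzoquinone intercepts ruthenium hydrides that would otherwise move the double bonds, and the MOM acetals, the methyl ether and the hindered ketone are spectators.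

Step 11
Reactants: 17 1-[7-methoxy-5,8-bis(methoxymethoxy)-2,2-dimethyl-2H-chromen-6-yl]-3-phenylpropan-1-one
Product: 18 flemistrictin D, 1-(5,8-dihydroxy-7-methoxy-2,2-dimethyl-2H-chromen-6-yl)-3-phenylpropan-1-one
Conditions: HCl (1.25 M in MeOH), degassed, Ar, 40 °C
Reagents that add atoms: none
Why: Acid-catalysed transacetalisation to methanol cleaves both MOM groups, whereas the aryl methyl ether, the ketone and the 2,2-dimethyl-2H-chromene are stable to dilute acid at this temperature, and exclusion of air protects the liberated hydroquinone.

Compound list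
1 | 1-(2,4-dihydroxy-6-methoxyphenyl)ethan-1-one (2',4'-dihydroxy-6'-methoxyacetophenone) | CC(=O)c1c(O)cc(O)cc1OC | starting material
2 | 1-[4-(benzyloxy)-2-hydroxy-6-methoxyphenyl]ethan-1-one | CC(=O)c1c(O)cc(OCc2ccccc2)cc1OC | intermediate
3 | potassium 3-acetyl-6-(benzyloxy)-4-hydroxy-2-methoxyphenyl sulfate | CC(=O)c1c(O)cc(OCc2ccccc2)c(OS(=O)(=O)[O-])c1OC.[K+] | intermediate
4 | 1-[4-(benzyloxy)-3,6-dihydroxy-2-methoxyphenyl]ethan-1-one | CC(=O)c1c(O)cc(OCc2ccccc2)c(O)c1OC | intermediate
5 | disodium 2-acetyl-5-(benzyloxy)-3-methoxybenzene-1,4-diolate | CC(=O)c1c([O-])cc(OCc2ccccc2)c([O-])c1OC.[Na+].[Na+] | intermediate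
6 | 1-[4-(benzyloxy)-2-methoxy-3,6-bis(methoxymethoxy)phenyl]ethan-1-one | CC(=O)c1c(OCOC)cc(OCc2ccccc2)c(OCOC)c1OC | intermediate
7 | benzaldehyde | O=Cc1ccccc1 | starting material
8 | (E)-1-[4-(benzyloxy)-2-methoxy-3,6-bis(methoxymethoxy)phenyl]-3-phenylprop-2-en-1-one | O=C(/C=C/c1ccccc1)c1c(OCOC)cc(OCc2ccccc2)c(OCOC)c1OC | intermediate
9 | 1-[4-hydroxy-2-methoxy-3,6-bis(methoxymethoxy)phenyl]-3-phenylpropan-1-one | O=C(CCc1ccccc1)c1c(OCOC)cc(O)c(OCOC)c1OC | intermediate
10 | 1-[4-hydroxy-5-iodo-2-methoxy-3,6-bis(methoxymethoxy)phenyl]-3-phenylpropan-1-one | O=C(CCc1ccccc1)c1c(OCOC)c(I)c(O)c(OCOC)c1OC | intermediate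
11 | 4,4,5,5-tetramethyl-2-vinyl-1,3,2-dioxaborolane | C=CB1OC(C)(C)C(C)(C)O1 | starting material
12 | 1-[4-hydroxy-2-methoxy-3,6-bis(methoxymethoxy)-5-vinylphenyl]-3-phenylpropan-1-one | O=C(CCc1ccccc1)c1c(OCOC)c(C=C)c(O)c(OCOC)c1OC | intermediate
13 | 2-methylbut-3-en-2-ol | C=CC(C)(C)O | starting material
14 | lithium 2-methylbut-3-en-2-olate | [Li+].[O-]C(C)(C)C=C | intermediate
15 | tert-butyl 2-methylbut-3-en-2-yl carbonate | C=CC(C)(C)OC(=O)OC(C)(C)C | intermediate
16 | 1-[2-methoxy-3,6-bis(methoxymethoxy)-4-(2-methylbut-3-en-2-yloxy)-5-vinylphenyl]-3-phenylpropan-1-one | C=Cc1c(OCOC)c(C(=O)CCc2ccccc2)c(OC)c(OCOC)c1OC(C)(C)C=C | intermediate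
17 | 1-[7-methoxy-5,8-bis(methoxymethoxy)-2,2-dimethyl-2H-chromen-6-yl]-3-phenylpropan-1-one (flemistrictin D bis-MOM ether) | COCOc1c(OC)c(C(=O)CCc2ccccc2)c(OCOC)c2c1OC(C)(C)C=C2 | intermediate
18 | flemistrictin D, 1-(5,8-dihydroxy-7-methoxy-2,2-dimethyl-2H-chromen-6-yl)-3-phenylpropan-1-one | COc1c(O)c2c(c(O)c1C(=O)CCc1ccccc1)C=CC(C)(C)O2 | target

Total step count: 11. Longest linear sequence: 10 (steps 1–7 and 9–11; step 8 is a side branch).

Steps most likely to fail

1. Step 10. The styrene is flanked on both sides and may take up ruthenium slowly. The alkene beside the quaternary carbon may also be reluctant to enter the metallacycle. Catalyst decay, hydride-induced alkene migration or intermolecular styrene coupling could then overtake ring closure. The fallback gives up metathesis and uses known chemistry. It sets out from 9 and comes back to the route at 17. Copper-catalysed O-alkylation of 9 with 3-chloro-3-methylbut-1-yne (CuCl2 cat., DBU, MeCN, 0 °C) should give the aryl 1,1-dimethylpropargyl ether F1. Heating this in o-xylene at about 140 °C triggers the aromatic propargyl Claisen rearrangement onto the only free ortho carbon (the later C4a). Enolisation, a 1,5-hydrogen shift and oxa-6π electrocyclisation follow and deliver 17 directly.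

2. Step 9. The hindered phenoxide may attack the unsubstituted allyl terminus. The tertiary ether may also re-ionise on palladium and drift to the linear isomer, and surplus alkoxide could bring the ketone enolate into play as a competing nucleophile. The fallback sets out from 12 and comes back at 16. The same copper-catalysed alkylation with 3-chloro-3-methylbut-1-yne should give the ortho-vinylaryl 1,1-dimethylpropargyl ether F2, which cannot rearrange productively because both ortho positions are blocked. Semihydrogenation over Lindlar catalyst with quinoline, stopped after one equivalent of hydrogen, then converts the alkyne into the vinyl group of 16. The terminal alkyne binds the poisoned surface much better than the styrene does.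

3. Step 2. The lipophilic phenoxide may dissolve poorly and convert slowly, and persulfate may over-oxidise the electron-rich ring, so the material balance could be poor. The fallback sets out from 2 and comes back at 4. Teuber oxidation with Fremy's salt (KH2PO4 buffer, acetone–water) should take the phenol, through its free para position, to 2-acetyl-5-(benzyloxy)-3-methoxy-1,4-benzoquinone F3. Aqueous sodium dithionite then reduces this quinone to 4.

Further compounds
F1 | step 10 | 1-[2-methoxy-3,6-bis(methoxymethoxy)-4-(2-methylbut-3-yn-2-yloxy)phenyl]-3-phenylpropan-1-one | C#CC(C)(C)Oc1cc(OCOC)c(C(=O)CCc2ccccc2)c(OC)c1OCOC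
F2 | step 9 | 1-[2-methoxy-3,6-bis(methoxymethoxy)-4-(2-methylbut-3-yn-2-yloxy)-5-vinylphenyl]-3-phenylpropan-1-one | C=Cc1c(OCOC)c(C(=O)CCc2ccccc2)c(OC)c(OCOC)c1OC(C)(C)C#C
F3 | step 2 | 2-acetyl-5-(benzyloxy)-3-methoxycyclohexa-2,5-diene-1,4-dione | CC(=O)C1=C(OC)C(=O)C(OCc2ccccc2)=CC1=O
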